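The constants used here belong to no real substance.

The vessel was closed, stirred and isothermal, and I charged it with X and J at two strengths of J, beta and gamma.

- beta: X 0.20 mM; J 0.240 mM; time 4.0 min
- gamma: X 0.20 mM; J 0.480 mM; time 4.0 min

    X → L (k1 = 0.0302 s⁻¹)
    X + J → X.J (k2 = 33.6 L mol⁻¹ s⁻¹)
    J + X.J → J.X.J (k3 = 742 L mol⁻¹ s⁻¹)
    J.X.J → G (k4 = 0.0369 s⁻¹)
    X.J ⇌ Z (K5 = 0.759, k5 = 0.0319 s⁻¹)

1. which of these there is most of at the end, counted by the X in it, beta (L / X / G / J.X.J)
2. which of these there is most of at the end, counted by the X in it, gamma (L / X / G / J.X.J)
3. amount of the one of these that there is most of at the end, in percent of the X charged, beta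
4. amount of the one of these that there is most of at the end, in percent of the X charged, gamma

X leaves by two roads: by itself to L with constant a = 0.0302 s⁻¹, or with J to X.J at the pseudo-first-order rate b[J], where b = 33.6 L mol⁻¹ s⁻¹. So I divided the one rate by the other, and time dropped out: of the X lost at a given J, the part going to L is φ = a/(a + b[J]). With J as charged this gave 78.9 % in beta and 65.2 % in gamma; I call φ the L share, a selectivity.

But X.J takes a second J at 0.178 s⁻¹ in beta, faster than the 0.0319 s⁻¹ of its turning to Z, and no arrow gives J back. So each captured X costs a pair of J, and I took J midway between the charge and its estimated end: 0.198 mM in beta and 0.410 mM in gamma. That raised φ to 82.0 % and 68.7 %. The reading comes at ten times the 0.38 min half-life of X by step 1 alone, so I applied φ to the whole charge and committed to L in both flasks.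

The forecast also named L at 80.5 % for beta and L at 67.5 % for gamma, holding that “the uncaptured direct product L dominates in both runs”; my beta figure stood 1.5 percentage points above its own.

The simulation gave L at 81.4 % in beta and L at 68.2 % in gamma. In gamma the half-life of X was 0.38 min by the road to L and, with 73.5 % of J left at the end, 0.97 min by capture, which puts φ at the end at 71.8 %; the yield in gamma lay below that and above the 65.2 % from J as charged. For gamma with 1.9 mM of J, φ as charged is 32.1 %; that flask held most of its X as G and ended with L at 33.7 %.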